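**Plan**
- Retrosynthesis: the C5''–Br bond is cut first. The pyrrole is then opened at C3''–C4''; both are unsubstituted CH positions, so each can be the terminus of a vinyl group, and this ring bond can come from alkene metathesis of an N1''-allyl/C2''-vinyl sulfonamide. The N1'' sulfonyl group later serves as the leaving group for aromatisation.
- The diene is cut at N1''–C5'' (allylation), C2''–C3'' (vinyl Grignard addition to an N-sulfonyl imine) and C2'–C2'' (formylation of the magnesiated oxazole). The oxazole goes back to an indole-3-carbaldehyde and TosMIC, and the aldehyde to the indole.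
- Forward: the indole is bought, the oxazole ring is built second (step 2), and the pyrrole ring is closed last as a 3-pyrroline (step 8). It is aromatised with loss of both sulfonyl groups (step 9) and brominated at C5'' (step 10).
- Stereochemistry: the target has no stereocentre. The only one on the way, C2'' in 13, 15 and 16, is made racemic and erased in step 9; imine 11 is E.

Key step: step 8

Remark: indole atoms are unprimed, oxazole atoms primed (O1', C2', N3', C4', C5') and pyrrole atoms double-primed (N1''–C5''); 6-bromo-4-methoxy-1H-indole is assumed to be purchasable, and tosyl (Ts) means 4-methylbenzenesulfonyl.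

**Step 1**
Reactants: 1 6-bromo-4-methoxy-1H-indole
Product: 3 6-bromo-4-methoxy-1H-indole-3-carbaldehyde, via indol-3-ylmethylidene dimethyliminium chloride 2 (not isolated)
Conditions: POCl3, DMF, 0 °C → 40 °C; then aq NaOH, 0 °C → 80 °C
Reagents that add atoms: N,N-dimethylformamide, CN(C)C=O; water, O
Why: Vilsmeier–Haack formylation, in which the chloroiminium ion attacks the most nucleophilic indole position C3 and the iminium salt 2 is hydrolysed to the aldehyde on basic work-up.

**Step 2**
Reactants: 3 6-bromo-4-methoxy-1H-indole-3-carbaldehyde; 4 tosylmethyl isocyanide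
Product: 6 5-(6-bromo-4-methoxy-1H-indol-3-yl)oxazole, via 4-tosyl-4,5-dihydrooxazole adduct 5 (not isolated)
Conditions: TosMIC, K2CO3, MeOH, reflux
Reagents that add atoms: tosylmethyl isocyanide (compound 4), Cc1ccc(S(=O)(=O)C[N+]#[C-])cc1
Why: Van Leusen oxazole synthesis, in which the TosMIC anion adds to the aldehyde, the alkoxide closes onto the isocyanide carbon to give oxazoline 5 and base-induced loss of toluenesulfinate aromatises it to the 5-substituted oxazole, the free indole N–H being tolerated.

**Step 3**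
Reactants: 6 5-(6-bromo-4-methoxy-1H-indol-3-yl)oxazole
Product: 7 5-(6-bromo-4-methoxy-1-tosylindol-3-yl)oxazole
Conditions: TsCl, Bu4NHSO4 (cat.), 50% aq NaOH, CH2Cl2, 0 °C → rt
Reagents that add atoms: 4-methylbenzenesulfonyl chloride, Cc1ccc(S(=O)(=O)Cl)cc1
Why: Phase-transfer N-sulfonylation of the indole nitrogen, which removes the acidic N–H before the metalation and damps the nucleophilicity of the indole in the later steps.

**Step 4**
Reactants: 7 5-(6-bromo-4-methoxy-1-tosylindol-3-yl)oxazole
Product: 10 5-(6-bromo-4-methoxy-1-tosylindol-3-yl)oxazole-2-carbaldehyde, via oxazol-2-ylmagnesium chloride 8 (not isolated), via magnesium hemiaminal alkoxide 9 (not isolated)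
Conditions: TMPMgCl·LiCl (TMP = 2,2,6,6-tetramethylpiperidide), THF, −20 °C; DMF, −20 °C → rt; aq NH4Cl
Reagents that add atoms: N,N-dimethylformamide, CN(C)C=O
Why: Directed magnesiation followed by Bouveault formylation, in which the Knochel–Hauser base removes the most acidic proton (oxazole C2'–H) without halogen–metal exchange at the aryl bromide, the magnesium species stays ring-closed and its DMF adduct 9 collapses to the aldehyde on work-up.

**Step 5**
Reactants: 10 5-(6-bromo-4-methoxy-1-tosylindol-3-yl)oxazole-2-carbaldehyde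
Product: 11 (E)-N-{[5-(6-bromo-4-methoxy-1-tosylindol-3-yl)oxazol-2-yl]methylidene}-4-methylbenzenesulfonamide
Conditions: TsNH2, Ti(OEt)4, CH2Cl2, 40 °C
Reagents that add atoms: 4-methylbenzenesulfonamide, Cc1ccc(S(N)(=O)=O)cc1
Why: Condensation of a primary sulfonamide with an aldehyde, with Ti(OEt)4 serving as Lewis acid and water scavenger, should give the E N-sulfonyl aldimine, which is taken on crude.

**Step 6**
Reactants: 11 (E)-N-{[5-(6-bromo-4-methoxy-1-tosylindol-3-yl)oxazol-2-yl]methylidene}-4-methylbenzenesulfonamide; 12 vinylmagnesium bromide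
Product: 13 racemic N-{1-[5-(6-bromo-4-methoxy-1-tosylindol-3-yl)oxazol-2-yl]prop-2-enyl}-4-methylbenzenesulfonamide
Conditions: CH2=CHMgBr, THF, −78 °C; aq NH4Cl
Reagents that add atoms: vinylmagnesium bromide (compound 12), C=C[Mg]Br
Why: 1,2-Addition of a Grignard reagent to an activated N-sulfonyl aldimine forms C2''–C3'', and since no chiral controller is present the new C2'' stereocentre arises as a racemate, which suffices because it is destroyed in step 9.

**Step 7**
Reactants: 13 racemic N-{1-[5-(6-bromo-4-methoxy-1-tosylindol-3-yl)oxazol-2-yl]prop-2-enyl}-4-methylbenzenesulfonamide; 14 allyl bromide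
Product: 15 racemic N-allyl-N-{1-[5-(6-bromo-4-methoxy-1-tosylindol-3-yl)oxazol-2-yl]prop-2-enyl}-4-methylbenzenesulfonamide
Conditions: allyl bromide, K2CO3, DMF, rt
Reagents that add atoms: allyl bromide (compound 14), C=CCBr
Why: SN2 N-alkylation of the acidic sulfonamide N–H with K2CO3, a base too weak to shift the vinyl double bond into conjugation with the oxazole.

**Step 8**
Reactants: 15 racemic N-allyl-N-{1-[5-(6-bromo-4-methoxy-1-tosylindol-3-yl)oxazol-2-yl]prop-2-enyl}-4-methylbenzenesulfonamide
Product: 16 racemic 5-(6-bromo-4-methoxy-1-tosylindol-3-yl)-2-(1-tosyl-2,5-dihydro-1H-pyrrol-2-yl)oxazole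
Conditions: RCl2Ru(=CHPh)(PCy3)(SIMes)-type second-generation Grubbs catalyst, RuCl2(=CHPh)(PCy3)(SIMes) (SIMes = 1,3-dimesitylimidazolidin-2-ylidene), 5 mol %, CH2Cl2 (0.02 M), 40 °C
Reagents that add atoms: none
Why: Ring-closing olefin metathesis: the catalyst RuCl2(=CHPh)(PCy3)(SIMes) exchanges its carbene onto the less hindered N-allyl terminus, the new alkylidene undergoes intramolecular [2+2] cycloaddition with the C2''-vinyl group, and the ruthenacyclobutane cycloreverts to the C3''=C4'' double bond while the two terminal CH2 groups leave as ethylene. The closest known reaction type is the closure of N-tosyl diallylamines, including 2-aryl-substituted ones, to N-tosyl-3-pyrrolines. The one ring formed is the five-membered 2,5-dihydropyrrole, closed at C3''–C4'' by metathesis of two terminal alkenes joined through C2''–N1''–C5''. No stereocentre is created, and the racemic C2'' centre is carried through unchanged. The selectivity needed is ring closure over intermolecular cross-metathesis and over alkene migration; it is secured by the short three-atom tether, the branching at C2'' and the bulky sulfonamide that turn the alkenes toward each other, and by dilution with ethylene allowed to escape. The sulfonamide nitrogen is non-basic and the oxazole nitrogen only a weak donor, so the catalyst should stay active.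

**Step 9**
Reactants: 16 racemic 5-(6-bromo-4-methoxy-1-tosylindol-3-yl)-2-(1-tosyl-2,5-dihydro-1H-pyrrol-2-yl)oxazole
Product: 19 5-(6-bromo-4-methoxy-1H-indol-3-yl)-2-(1H-pyrrol-2-yl)oxazole, via 2H-pyrrole tautomer 17 (not isolated), via indole-N-tosyl pyrrole 18 (not isolated)
Conditions: KOtBu (6 equiv), THF, 0 °C → rt; then H2O, 60 °C
Reagents that add atoms: none
Why: Base-induced E1cB elimination of toluenesulfinate from the N-sulfonyl-3-pyrroline (C2''–H is acidified by the oxazole, the alkene and the sulfonamide) gives 2H-pyrrole 17, which tautomerises to the aromatic 1H-pyrrole 18, and the KOH formed on adding water then hydrolyses the indole N–S bond with the indolide as leaving group.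

**Step 10**
Reactants: 19 5-(6-bromo-4-methoxy-1H-indol-3-yl)-2-(1H-pyrrol-2-yl)oxazole
Product: 20 2-(5-bromo-1H-pyrrol-2-yl)-5-(6-bromo-4-methoxy-1H-indol-3-yl)oxazole
Conditions: NBS (1.0 equiv), THF, −78 °C, dark
Reagents that add atoms: N-bromosuccinimide, O=C1CCC(=O)N1Br
Why: Electrophilic aromatic bromination, in which one equivalent of NBS at low temperature should attack the free α-position C5'' of the 2-substituted pyrrole faster than the C3-blocked, bromine-bearing indole.

**Compound list**
1 | 6-bromo-4-methoxy-1H-indole | COc1cc(Br)cc2[nH]ccc12 | starting material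
2 | (6-bromo-4-methoxy-1H-indol-3-yl)methylidene-dimethyliminium chloride (formed in situ) | COc1cc(Br)cc2[nH]cc(C=[N+](C)C)c12.[Cl-] | intermediate
3 | 6-bromo-4-methoxy-1H-indole-3-carbaldehyde | COc1cc(Br)cc2[nH]cc(C=O)c12 | intermediate
4 | tosylmethyl isocyanide (TosMIC) | Cc1ccc(S(=O)(=O)C[N+]#[C-])cc1 | starting material
5 | 5-(6-bromo-4-methoxy-1H-indol-3-yl)-4-tosyl-4,5-dihydrooxazole, racemic, configuration at C4/C5 inconsequential (formed in situ) | COc1cc(Br)cc2[nH]cc(C3OC=NC3S(=O)(=O)c3ccc(C)cc3)c12 | intermediate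
6 | 5-(6-bromo-4-methoxy-1H-indol-3-yl)oxazole | COc1cc(Br)cc2[nH]cc(-c3cnco3)c12 | intermediate
7 | 5-(6-bromo-4-methoxy-1-tosylindol-3-yl)oxazole | COc1cc(Br)cc2c1c(-c1cnco1)cn2S(=O)(=O)c1ccc(C)cc1 | intermediate
8 | [5-(6-bromo-4-methoxy-1-tosylindol-3-yl)oxazol-2-yl]magnesium chloride, LiCl complex (formed in situ) | COc1cc(Br)cc2c1c(-c1cnc([Mg]Cl)o1)cn2S(=O)(=O)c1ccc(C)cc1.[Li+].[Cl-] | intermediate
9 | chloromagnesium alkoxide of [5-(6-bromo-4-methoxy-1-tosylindol-3-yl)oxazol-2-yl](dimethylamino)methanol, racemic (formed in situ) | COc1cc(Br)cc2c1c(-c1cnc(C(O[Mg]Cl)N(C)C)o1)cn2S(=O)(=O)c1ccc(C)cc1 | intermediate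
10 | 5-(6-bromo-4-methoxy-1-tosylindol-3-yl)oxazole-2-carbaldehyde | COc1cc(Br)cc2c1c(-c1cnc(C=O)o1)cn2S(=O)(=O)c1ccc(C)cc1 | intermediate
11 | (E)-N-{[5-(6-bromo-4-methoxy-1-tosylindol-3-yl)oxazol-2-yl]methylidene}-4-methylbenzenesulfonamide | COc1cc(Br)cc2c1c(-c1cnc(/C=N/S(=O)(=O)c3ccc(C)cc3)o1)cn2S(=O)(=O)c1ccc(C)cc1 | intermediate
12 | vinylmagnesium bromide | C=C[Mg]Br | starting material
13 | racemic N-{1-[5-(6-bromo-4-methoxy-1-tosylindol-3-yl)oxazol-2-yl]prop-2-enyl}-4-methylbenzenesulfonamide | COc1cc(Br)cc2c1c(-c1cnc(C(C=C)NS(=O)(=O)c3ccc(C)cc3)o1)cn2S(=O)(=O)c1ccc(C)cc1 | intermediate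
14 | allyl bromide | C=CCBr | starting material
15 | racemic N-allyl-N-{1-[5-(6-bromo-4-methoxy-1-tosylindol-3-yl)oxazol-2-yl]prop-2-enyl}-4-methylbenzenesulfonamide | COc1cc(Br)cc2c1c(-c1cnc(C(C=C)N(CC=C)S(=O)(=O)c3ccc(C)cc3)o1)cn2S(=O)(=O)c1ccc(C)cc1 | intermediate
16 | racemic 5-(6-bromo-4-methoxy-1-tosylindol-3-yl)-2-(1-tosyl-2,5-dihydro-1H-pyrrol-2-yl)oxazole | COc1cc(Br)cc2c1c(-c1cnc(C3C=CCN3S(=O)(=O)c3ccc(C)cc3)o1)cn2S(=O)(=O)c1ccc(C)cc1 | intermediate
17 | 5-(6-bromo-4-methoxy-1-tosylindol-3-yl)-2-(2H-pyrrol-5-yl)oxazole (formed in situ) | COc1cc(Br)cc2c1c(-c1cnc(C3=NCC=C3)o1)cn2S(=O)(=O)c1ccc(C)cc1 | intermediate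
18 | 5-(6-bromo-4-methoxy-1-tosylindol-3-yl)-2-(1H-pyrrol-2-yl)oxazole (formed in situ) | COc1cc(Br)cc2c1c(-c1cnc(-c3ccc[nH]3)o1)cn2S(=O)(=O)c1ccc(C)cc1 | intermediate
19 | 5-(6-bromo-4-methoxy-1H-indol-3-yl)-2-(1H-pyrrol-2-yl)oxazole | COc1cc(Br)cc2[nH]cc(-c3cnc(-c4ccc[nH]4)o3)c12 | intermediate
20 | 2-(5-bromo-1H-pyrrol-2-yl)-5-(6-bromo-4-methoxy-1H-indol-3-yl)oxazole (achiral) | COc1cc(Br)cc2[nH]cc(-c3cnc(-c4ccc(Br)[nH]4)o3)c12 | target

**Totals**
Total step count: 10. Longest linear sequence: 10 steps, from 1 to 20.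

**Steps most likely to fail**

Step 10. Site selectivity of the bromination may be poor, since both heteroaromatic rings carry a free N–H and are electron-rich. Attack at C3''/C4'', at indole C2, C5 or C7, or a second bromination could compete with the wanted attack at C5''. The fallback changes the order of deprotection so that the indole stays deactivated during bromination. It sets out from 16, which is treated with KOtBu (2 equiv) in THF at −20 °C and quenched cold with aq NH4Cl. Elimination and tautomerisation should then occur while the indole sulfonamide survives, and 18 is isolated. NBS in THF at −78 °C should then brominate only the pyrrole α-position to give 2-(5-bromo-1H-pyrrol-2-yl)-5-(6-bromo-4-methoxy-1-tosylindol-3-yl)oxazole F1. Aqueous KOH in THF/MeOH at 50 °C removes the tosyl group, and the route is rejoined at 20.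

Step 9. The alkoxide may move the ring double bond to the enamide position without expelling sulfinate, the indole N–S bond may be cleaved incompletely, or the material may degrade under hot base. The fallback aromatises by oxidation instead of elimination. It sets out from 16, which is dehydrogenated with DDQ in toluene at 80 °C to 5-(6-bromo-4-methoxy-1-tosylindol-3-yl)-2-(1-tosylpyrrol-2-yl)oxazole F2. Both N-sulfonyl groups, on pyrrole and indole, are then hydrolysed with KOH in MeOH/THF/H2O at 60 °C, and the route is rejoined at 19.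

Step 5. The condensation may stay incomplete, and the very electrophilic heteroaryl N-sulfonyl imine may hydrolyse back to the aldehyde during work-up, so that little imine reaches step 6. The fallback forms the C2''–N1'' bond by substitution instead of by addition to an imine. It sets out from 10, to which vinylmagnesium bromide is added (THF, −78 °C; aq NH4Cl) to give racemic 1-[5-(6-bromo-4-methoxy-1-tosylindol-3-yl)oxazol-2-yl]prop-2-en-1-ol F3. A Mitsunobu reaction with tert-butyl tosylcarbamate (PPh3, DIAD, THF, 0 °C → rt) should give racemic tert-butyl N-{1-[5-(6-bromo-4-methoxy-1-tosylindol-3-yl)oxazol-2-yl]prop-2-enyl}-N-tosylcarbamate F4. TFA in CH2Cl2 at 0 °C removes the tert-butoxycarbonyl group, and the route is rejoined at 13.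

**Further compounds**
F1 | step 10 | 2-(5-bromo-1H-pyrrol-2-yl)-5-(6-bromo-4-methoxy-1-tosylindol-3-yl)oxazole | COc1cc(Br)cc2c1c(-c1cnc(-c3ccc(Br)[nH]3)o1)cn2S(=O)(=O)c1ccc(C)cc1
F2 | step 9 | 5-(6-bromo-4-methoxy-1-tosylindol-3-yl)-2-(1-tosylpyrrol-2-yl)oxazole | COc1cc(Br)cc2c1c(-c1cnc(-c3cccn3S(=O)(=O)c3ccc(C)cc3)o1)cn2S(=O)(=O)c1ccc(C)cc1
F3 | step 5 | racemic 1-[5-(6-bromo-4-methoxy-1-tosylindol-3-yl)oxazol-2-yl]prop-2-en-1-ol | COc1cc(Br)cc2c1c(-c1cnc(C(O)C=C)o1)cn2S(=O)(=O)c1ccc(C)cc1
F4 | step 5 | racemic tert-butyl N-{1-[5-(6-bromo-4-methoxy-1-tosylindol-3-yl)oxazol-2-yl]prop-2-enyl}-N-tosylcarbamate | COc1cc(Br)cc2c1c(-c1cnc(C(C=C)N(C(=O)OC(C)(C)C)S(=O)(=O)c3ccc(C)cc3)o1)cn2S(=O)(=O)c1ccc(C)cc1
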